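Carotenoid numbering is used; primed atoms belong to the half without hydroxyl. The route rests on cutting the C14'–C15' single bond that links the C13'=C14' and C15'=C15 alkenes. The key step exploits the methyl branch on C13'. A nor-methyl C18 dienyne ending in C13'≡C14'H undergoes zirconium-catalysed syn-methylalumination, and the alkenylalane is cross-coupled in the same flask with a C21 (E)-bromotetraene. One operation installs the C13' methyl, fixes E-C13'=C14' and forges C14'–C15'. Both hexahydrobenzofuran rings are made earlier by gold-catalysed cycloisomerisation of α-hydroxyallenes. Their axes, set by syn or anti SN2' hydride opening of alkynyl oxiranes, encode C8' and C8.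

Key step: step 28

Remark on the chemistry: the target is read as the all-E (3R,5S,8S,5'R,8'S) isomer; allene axes are written in SMILES on the central allene carbon, with the terminal hydrogen explicit.

Step 1
Reactants: 1 ethyl acetoacetate
Product: 2 ethyl (2E)-3-(trifluoromethylsulfonyloxy)but-2-enoate
Conditions: Tf2O, aq. Me4NOH, hexanes, 5 °C
Reagents that add atoms: trifluoromethanesulfonic anhydride O=S(=O)(OS(=O)(=O)C(F)(F)F)C(F)(F)F
Why: O-sulfonylation of the β-keto ester enolate under two-phase Schotten–Baumann-type conditions, where the non-chelating ammonium counter-ion should favour the E enolate and hence the E enol triflate.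

Step 2
Reactants: 2 ethyl (2E)-3-(trifluoromethylsulfonyloxy)but-2-enoate
Product: 3 (2E)-4-hydroxybut-2-en-2-yl trifluoromethanesulfonate
Conditions: i-Bu2AlH (2.2 equiv), CH2Cl2, −78 °C; aq. potassium sodium tartrate
Reagents that add atoms: none
Why: 1,2-reduction of a conjugated ester by a dialkylaluminium hydride, which at low temperature leaves the vinyl triflate and the alkene geometry untouched.

Step 3
Reactants: 4 3-bromo-1-(trimethylsilyl)prop-1-yne; 5 triethyl phosphite
Product: 6 diethyl [3-(trimethylsilyl)prop-2-yn-1-yl]phosphonate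
Conditions: neat, 130 °C, volatile halide distilled off
Reagents that add atoms: none
Why: Michaelis–Arbuzov reaction of a primary propargylic bromide.

Step 4
Reactants: 7 acetylene
Product: 8 (E)-1-bromo-2-iodoethene
Conditions: IBr, 48 % aq. HBr, 0 °C
Reagents that add atoms: iodine monobromide BrI
Why: electrophilic anti-addition of the interhalogen across the triple bond gives the E dihalide with two halogens of different reactivity.

Step 5
Reactants: 9 β-cyclocitral
Product: 10 β-cyclogeraniol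
Conditions: NaBH4, MeOH, 0 °C
Reagents that add atoms: none
Why: 1,2-reduction of the hindered enal by borohydride gives the allylic alcohol that will direct the epoxidation.

Step 6
Reactants: 10 β-cyclogeraniol
Product: 11 [(1R,6R)-2,2,6-trimethyl-7-oxabicyclo[4.1.0]heptan-1-yl]methanol
Conditions: Ti(OiPr)4 (cat.), D-(−)-diethyl tartrate (cat.), t-BuOOH, 4 Å molecular sieves, CH2Cl2, −20 °C
Reagents that add atoms: tert-butyl hydroperoxide CC(C)(C)OO
Why: Sharpless asymmetric epoxidation, in which the D-(−)-tartrate should direct the titanium-bound peroxide to the face of the tetrasubstituted C5'=C6' alkene that gives the (1R,6R)-oxirane and so sets C5' (R) of the target.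

Step 7
Reactants: 11 [(1R,6R)-2,2,6-trimethyl-7-oxabicyclo[4.1.0]heptan-1-yl]methanol
Product: 12 (1S,6R)-2,2,6-trimethyl-7-oxabicyclo[4.1.0]heptane-1-carbaldehyde
Conditions: n-Pr4N[RuO4] (cat.), N-methylmorpholine N-oxide, 4 Å molecular sieves, CH2Cl2, rt
Reagents that add atoms: none
Why: the neutral Ley–Griffith oxidation should spare the acid-sensitive oxirane, and the aldehyde has no α-hydrogen, so it cannot epimerise (the descriptor changes only through priorities).

Step 8
Reactants: 12 (1S,6R)-2,2,6-trimethyl-7-oxabicyclo[4.1.0]heptane-1-carbaldehyde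
Product: 13 (1R,6R)-1-ethynyl-2,2,6-trimethyl-7-oxabicyclo[4.1.0]heptane
Conditions: dimethyl (1-diazo-2-oxopropyl)phosphonate, K2CO3, MeOH, rt
Reagents that add atoms: dimethyl (1-diazo-2-oxopropyl)phosphonate COP(=O)(OC)C(=[N+]=[N-])C(C)=O
Why: the Ohira–Bestmann variant of the Seyferth–Gilbert homologation turns the non-enolisable aldehyde into the terminal alkyne (C7'≡C8') under mild carbonate conditions that spare the oxirane.

Step 9
Reactants: 13 (1R,6R)-1-ethynyl-2,2,6-trimethyl-7-oxabicyclo[4.1.0]heptane; 2 ethyl (2E)-3-(trifluoromethylsulfonyloxy)but-2-enoate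
Product: 14 ethyl (2E)-3-methyl-5-[(1R,6R)-2,2,6-trimethyl-7-oxabicyclo[4.1.0]heptan-1-yl]pent-2-en-4-ynoate
Conditions: Pd(PPh3)4 (cat.), CuI (cat.), i-Pr2NH, THF, rt
Reagents that add atoms: none
Why: Sonogashira coupling of the terminal alkyne with the activated vinyl triflate proceeds with retention, so the E geometry of 2 becomes E-C9'=C10'.

Step 10
Reactants: 14 ethyl (2E)-3-methyl-5-[(1R,6R)-2,2,6-trimethyl-7-oxabicyclo[4.1.0]heptan-1-yl]pent-2-en-4-ynoate
Product: 16 (2E)-5-[(2R)-2-hydroxy-2,6,6-trimethylcyclohexylidene]-3-methylpenta-2,4-dien-1-ol (allene axis R), via aluminium alkoxide 15 (not isolated)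
Conditions: i-Bu2AlH (5 equiv), CH2Cl2, −78 → 0 °C; aq. potassium sodium tartrate
Reagents that add atoms: none
Why: the ester is first reduced to the allylic alkoxide, then aluminium bound to the oxirane oxygen hands hydride to C8' on the same face (syn SN2' opening of an alkynyl oxirane), so centre-to-axis transfer should give the R allene while the C5'–O bond stays intact.

Step 11
Reactants: 16 (2E)-5-[(2R)-2-hydroxy-2,6,6-trimethylcyclohexylidene]-3-methylpenta-2,4-dien-1-ol (allene axis R)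
Product: 17 (2E)-3-[(2S,7aR)-4,4,7a-trimethyl-2,4,5,6,7,7a-hexahydro-1-benzofuran-2-yl]but-2-en-1-ol
Conditions: AuCl3 (2 mol %), THF, rt, dark
Reagents that add atoms: none
Why: gold-catalysed 5-endo cycloisomerisation of an α-hydroxyallene to a 2,5-dihydrofuran, in which the C5' hydroxyl attacks C8' anti to the gold-bound C7'=C8' bond and protodeauration follows, so the axis is translated into C8' (S) with the side chain cis to the C5' methyl group.

Step 12
Reactants: 17 (2E)-3-[(2S,7aR)-4,4,7a-trimethyl-2,4,5,6,7,7a-hexahydro-1-benzofuran-2-yl]but-2-en-1-ol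
Product: 18 (2E)-3-[(2S,7aR)-4,4,7a-trimethyl-2,4,5,6,7,7a-hexahydro-1-benzofuran-2-yl]but-2-enal
Conditions: MnO2, CH2Cl2, rt
Reagents that add atoms: none
Why: MnO2 oxidises only the primary allylic alcohol under neutral conditions that do not touch the doubly allylic ether.

Step 13
Reactants: 18 (2E)-3-[(2S,7aR)-4,4,7a-trimethyl-2,4,5,6,7,7a-hexahydro-1-benzofuran-2-yl]but-2-enal; 6 diethyl [3-(trimethylsilyl)prop-2-yn-1-yl]phosphonate
Product: 20 (2S,7aR)-2-[(2E,4E)-hepta-2,4-dien-6-yn-2-yl]-4,4,7a-trimethyl-2,4,5,6,7,7a-hexahydro-1-benzofuran, via silylated dienyne 19 (not isolated)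
Conditions: 6, NaN(SiMe3)2, THF, −78 °C; add 18, −78 → 0 °C; then MeOH, K2CO3, rt
Reagents that add atoms: none
Why: Horner–Wadsworth–Emmons olefination with the preformed propargylic phosphonate anion is E-selective for C11'=C12', and carbonate in methanol then removes the alkynyl silyl group in the same flask under basic conditions that the acid-labile ring tolerates.

Step 14
Reactants: 21 ketoisophorone (2,6,6-trimethylcyclohex-2-ene-1,4-dione)
Product: 22 (4R)-4-hydroxy-2,6,6-trimethylcyclohex-2-en-1-one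
Conditions: [RuCl(p-cymene)((R,R)-TsDPEN)] (cat.), i-PrOH, rt
Reagents that add atoms: none
Why: Noyori-type asymmetric transfer hydrogenation reduces the unhindered C4 carbonyl of the enedione, the alkene taking the place of the aryl group in the usual model, so the (R,R)-catalyst should set the R carbinol that becomes C3.

Step 15
Reactants: 22 (4R)-4-hydroxy-2,6,6-trimethylcyclohex-2-en-1-one
Product: 23 (4R)-4-(tert-butyldimethylsilyloxy)-2,6,6-trimethylcyclohex-2-en-1-one
Conditions: t-BuMe2SiCl, imidazole, DMF, rt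
Reagents that add atoms: tert-butyldimethylsilyl chloride CC(C)(C)[Si](C)(C)Cl
Why: standard silylation protects the secondary alcohol for the hydride and organometallic steps ahead.

Step 16
Reactants: 23 (4R)-4-(tert-butyldimethylsilyloxy)-2,6,6-trimethylcyclohex-2-en-1-one
Product: 25 (4S)-4-(tert-butyldimethylsilyloxy)-2,6,6-trimethylcyclohex-1-en-1-yl trifluoromethanesulfonate, via lithium enolate 24 (not isolated)
Conditions: LiBH(s-Bu)3, THF, −78 °C; then PhNTf2, −78 °C → rt
Reagents that add atoms: N-phenylbis(trifluoromethanesulfonimide) O=S(=O)(N(c1ccccc1)S(=O)(=O)C(F)(F)F)C(F)(F)F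
Why: conjugate reduction with enolate trapping, in which the gem-dimethyl group blocks 1,2-attack, the bulky borohydride adds to the unsubstituted β-carbon, and O-triflation fixes the tetrasubstituted enolate regiospecifically (the carbinol centre is untouched and only its descriptor changes).

Step 17
Reactants: 25 (4S)-4-(tert-butyldimethylsilyloxy)-2,6,6-trimethylcyclohex-1-en-1-yl trifluoromethanesulfonate
Product: 26 methyl (4S)-4-(tert-butyldimethylsilyloxy)-2,6,6-trimethylcyclohex-1-ene-1-carboxylate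
Conditions: Pd(OAc)2 (cat.), PPh3, CO (1 atm), MeOH, Et3N, DMF, 50 °C
Reagents that add atoms: carbon monoxide [C-]#[O+]; methanol CO
Why: palladium-catalysed methoxycarbonylation of the vinyl triflate (oxidative addition, CO insertion, methanolysis) installs C7.

Step 18
Reactants: 26 methyl (4S)-4-(tert-butyldimethylsilyloxy)-2,6,6-trimethylcyclohex-1-ene-1-carboxylate
Product: 27 [(4S)-4-(tert-butyldimethylsilyloxy)-2,6,6-trimethylcyclohex-1-en-1-yl]methanol
Conditions: i-Bu2AlH (2.5 equiv), CH2Cl2, −78 °C; aq. potassium sodium tartrate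
Reagents that add atoms: none
Why: aluminium hydride reduction of the conjugated ester gives the allylic alcohol, and the silyl ether is inert.

Step 19
Reactants: 27 [(4S)-4-(tert-butyldimethylsilyloxy)-2,6,6-trimethylcyclohex-1-en-1-yl]methanol
Product: 28 [(1S,4R,6S)-4-(tert-butyldimethylsilyloxy)-2,2,6-trimethyl-7-oxabicyclo[4.1.0]heptan-1-yl]methanol
Conditions: Ti(OiPr)4 (cat.), L-(+)-diethyl tartrate (cat.), t-BuOOH, 4 Å molecular sieves, CH2Cl2, −20 °C
Reagents that add atoms: tert-butyl hydroperoxide CC(C)(C)OO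
Why: Sharpless asymmetric epoxidation with the L-(+)-tartrate should deliver oxygen to the face opposite to the silyloxy group, so reagent control sets C5 (S) and C6 with the oxirane trans to the C3–O bond.

Step 20
Reactants: 28 [(1S,4R,6S)-4-(tert-butyldimethylsilyloxy)-2,2,6-trimethyl-7-oxabicyclo[4.1.0]heptan-1-yl]methanol
Product: 29 (1R,4R,6S)-4-(tert-butyldimethylsilyloxy)-2,2,6-trimethyl-7-oxabicyclo[4.1.0]heptane-1-carbaldehyde
Conditions: n-Pr4N[RuO4] (cat.), N-methylmorpholine N-oxide, 4 Å molecular sieves, CH2Cl2, rt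
Reagents that add atoms: none
Why: Ley–Griffith oxidation under neutral conditions preserves the oxirane and the silyl ether, and no α-hydrogen is present.

Step 21
Reactants: 29 (1R,4R,6S)-4-(tert-butyldimethylsilyloxy)-2,2,6-trimethyl-7-oxabicyclo[4.1.0]heptane-1-carbaldehyde
Product: 30 (1S,4R,6S)-4-(tert-butyldimethylsilyloxy)-1-ethynyl-2,2,6-trimethyl-7-oxabicyclo[4.1.0]heptane
Conditions: dimethyl (1-diazo-2-oxopropyl)phosphonate, K2CO3, MeOH, rt
Reagents that add atoms: dimethyl (1-diazo-2-oxopropyl)phosphonate COP(=O)(OC)C(=[N+]=[N-])C(C)=O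
Why: Ohira–Bestmann homologation gives the terminal alkyne (C7≡C8), and the silyl ether and oxirane tolerate carbonate in methanol.

Step 22
Reactants: 30 (1S,4R,6S)-4-(tert-butyldimethylsilyloxy)-1-ethynyl-2,2,6-trimethyl-7-oxabicyclo[4.1.0]heptane; 3 (2E)-4-hydroxybut-2-en-2-yl trifluoromethanesulfonate
Product: 31 (2E)-5-[(1S,4R,6S)-4-(tert-butyldimethylsilyloxy)-2,2,6-trimethyl-7-oxabicyclo[4.1.0]heptan-1-yl]-3-methylpent-2-en-4-yn-1-ol
Conditions: Pd(PPh3)4 (cat.), CuI (cat.), i-Pr2NH, THF, rt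
Reagents that add atoms: none
Why: Sonogashira coupling with retention of the vinyl triflate geometry gives E-C9=C10, and the alcohol oxidation level avoids a conjugate acceptor in the copper hydride step that follows.

Step 23
Reactants: 31 (2E)-5-[(1S,4R,6S)-4-(tert-butyldimethylsilyloxy)-2,2,6-trimethyl-7-oxabicyclo[4.1.0]heptan-1-yl]-3-methylpent-2-en-4-yn-1-ol
Product: 33 (2E)-5-[(2S,4R)-4-(tert-butyldimethylsilyloxy)-2-hydroxy-2,6,6-trimethylcyclohexylidene]-3-methylpenta-2,4-dien-1-ol (allene axis R), via bis-silyl ether 32 (not isolated)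
Conditions: CuCl (5 mol %), NaOt-Bu (5 mol %), 1,3-bis(2,6-diisopropylphenyl)imidazolium chloride (5 mol %), (EtO)2MeSiH (3 equiv), toluene, 0 °C → rt; then K2CO3, aq. MeOH
Reagents that add atoms: none
Why: copper hydride-catalysed SN2' reduction of a propargylic oxirane, in which syn-hydrocupration (H to C8, Cu to C7) and anti β-elimination of the C6–O bond place hydride anti to oxygen, so the axis has the opposite relative sense to that of step 10, and carbonate then cleaves the labile alkoxysilyl ethers but not the tert-butyldimethylsilyl ether.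

Step 24
Reactants: 33 (2E)-5-[(2S,4R)-4-(tert-butyldimethylsilyloxy)-2-hydroxy-2,6,6-trimethylcyclohexylidene]-3-methylpenta-2,4-dien-1-ol (allene axis R)
Product: 34 (2E)-3-[(2S,6R,7aS)-6-(tert-butyldimethylsilyloxy)-4,4,7a-trimethyl-2,4,5,6,7,7a-hexahydro-1-benzofuran-2-yl]but-2-en-1-ol
Conditions: AuCl3 (2 mol %), THF, rt, dark
Reagents that add atoms: none
Why: the same gold-catalysed 5-endo cycloisomerisation of an α-hydroxyallene transfers the axis into C8 (S), this time with the side chain trans to the C5 methyl group.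

Step 25
Reactants: 34 (2E)-3-[(2S,6R,7aS)-6-(tert-butyldimethylsilyloxy)-4,4,7a-trimethyl-2,4,5,6,7,7a-hexahydro-1-benzofuran-2-yl]but-2-en-1-ol
Product: 35 (2E)-3-[(2S,6R,7aS)-6-(tert-butyldimethylsilyloxy)-4,4,7a-trimethyl-2,4,5,6,7,7a-hexahydro-1-benzofuran-2-yl]but-2-enal
Conditions: MnO2, CH2Cl2, rt
Reagents that add atoms: none
Why: selective neutral oxidation of the primary allylic alcohol by MnO2.

Step 26
Reactants: 35 (2E)-3-[(2S,6R,7aS)-6-(tert-butyldimethylsilyloxy)-4,4,7a-trimethyl-2,4,5,6,7,7a-hexahydro-1-benzofuran-2-yl]but-2-enal; 6 diethyl [3-(trimethylsilyl)prop-2-yn-1-yl]phosphonate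
Product: 37 (2S,6R,7aS)-6-(tert-butyldimethylsilyloxy)-2-[(2E,4E)-hepta-2,4-dien-6-yn-2-yl]-4,4,7a-trimethyl-2,4,5,6,7,7a-hexahydro-1-benzofuran, via silylated dienyne 36 (not isolated)
Conditions: 6, NaN(SiMe3)2, THF, −78 °C; add 35, −78 → 0 °C; then MeOH, K2CO3, rt
Reagents that add atoms: none
Why: E-selective Horner–Wadsworth–Emmons olefination (C11=C12) followed by carbonate-mediated cleavage of the carbon–silicon bond only, since the oxygen-bound silyl group is stable to these conditions.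

Step 27
Reactants: 37 (2S,6R,7aS)-6-(tert-butyldimethylsilyloxy)-2-[(2E,4E)-hepta-2,4-dien-6-yn-2-yl]-4,4,7a-trimethyl-2,4,5,6,7,7a-hexahydro-1-benzofuran; 8 (E)-1-bromo-2-iodoethene
Product: 39 (2S,6R,7aS)-2-[(2E,4E,6E,8E)-9-bromo-6-methylnona-2,4,6,8-tetraen-2-yl]-6-(tert-butyldimethylsilyloxy)-4,4,7a-trimethyl-2,4,5,6,7,7a-hexahydro-1-benzofuran, via alkenylalane 38 (not isolated)
Conditions: Me3Al (2 equiv), Cp2ZrCl2 (0.25 equiv), ClCH2CH2Cl, rt; volatiles removed in vacuo; THF, 8 (1.5 equiv), Pd2(dba)3 (cat.), P(2-furyl)3 (cat.), ZnCl2 (co-catalyst), DMF, rt; cold dilute aq. NaOH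
Reagents that add atoms: trimethylaluminium C[Al](C)C
Why: zirconium-catalysed syn-methylalumination of the terminal alkyne followed by Negishi-type coupling at the more reactive carbon–iodine bond of 8 builds E-C13=C14 and keeps E-C15=C15', leaving the carbon–bromine bond for the next coupling.

Step 28
Reactants: 20 (2S,7aR)-2-[(2E,4E)-hepta-2,4-dien-6-yn-2-yl]-4,4,7a-trimethyl-2,4,5,6,7,7a-hexahydro-1-benzofuran; 39 (2S,6R,7aS)-2-[(2E,4E,6E,8E)-9-bromo-6-methylnona-2,4,6,8-tetraen-2-yl]-6-(tert-butyldimethylsilyloxy)-4,4,7a-trimethyl-2,4,5,6,7,7a-hexahydro-1-benzofuran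
Product: 41 3-O-(tert-butyldimethylsilyl) ether of the target, via alkenylalane 40 (not isolated)
Conditions: 20 (1.3 equiv), Me3Al (2 equiv), Cp2ZrCl2 (0.25 equiv), ClCH2CH2Cl, rt; volatiles removed in vacuo; THF, 39, Pd2(dba)3 (cat.), P(2-furyl)3 (cat.), ZnCl2 (co-catalyst), DMF, rt, dark; cold dilute aq. NaOH
Reagents that add atoms: trimethylaluminium C[Al](C)C
Why: Me3Al and Cp2ZrCl2 generate a methylzirconium–aluminium species that adds methyl and metal syn across the terminal C13'≡C14'H bond of 20, methyl to the internal C13' and aluminium to C14', giving alane 40. After the excess Me3Al is stripped off, zerovalent palladium inserts into the C15'–Br bond of 39, ZnCl2 relays the alkenyl group from aluminium to palladium, and reductive elimination forges C14'–C15' with retention at both sp2 carbons. The closest known reaction type is zirconium-catalysed carboalumination followed by Negishi coupling, which is established for methyl-branched conjugated polyenes, polyenynes included. No ring is closed and no stereocentre is created: E-C13'=C14' follows from the syn addition, E-C15'=C15 is carried over from 39, and C5', C8', C3, C5 and C8 are spectators. The step needs regio- and chemoselective methylmetalation of the single terminal alkyne beside three alkenes, which the strong preference of the bulky reagent for unhindered triple bonds secures. It also needs the doubly allylic C8'–O and C8–O bonds to survive, which is helped by the steric shielding of both ring oxygens (quaternary C5' or C5 on one side, branched C8' or C8 on the other), by short contact at room temperature and by the basic quench.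

Step 29
Reactants: 41 3-O-(tert-butyldimethylsilyl) ether of the target
Product: 42 (3R,5S,8S,5'R,8'S)-5,8:5',8'-diepoxy-5,8,5',8'-tetrahydro-β,β-caroten-3-ol (target)
Conditions: n-Bu4NF, THF, rt, dark, argon
Reagents that add atoms: none
Why: fluoride-induced desilylation is basic and not acidic, which avoids epimerisation at C8 and C8' of the furanoid rings and leaves the polyene geometry alone.

Compound list
1 | ethyl acetoacetate | CCOC(=O)CC(C)=O | starting material
2 | ethyl (2E)-3-(trifluoromethylsulfonyloxy)but-2-enoate | CCOC(=O)/C=C(\C)OS(=O)(=O)C(F)(F)F | intermediate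
3 | (2E)-4-hydroxybut-2-en-2-yl trifluoromethanesulfonate | OC/C=C(\C)OS(=O)(=O)C(F)(F)F | intermediate
4 | 3-bromo-1-(trimethylsilyl)prop-1-yne | C[Si](C)(C)C#CCBr | starting material
5 | triethyl phosphite | CCOP(OCC)OCC | starting material
6 | diethyl [3-(trimethylsilyl)prop-2-yn-1-yl]phosphonate | CCOP(=O)(CC#C[Si](C)(C)C)OCC | intermediate
7 | acetylene | C#C | starting material
8 | (E)-1-bromo-2-iodoethene | Br/C=C/I | intermediate
9 | β-cyclocitral (2,6,6-trimethylcyclohex-1-ene-1-carbaldehyde) | CC1=C(C=O)C(C)(C)CCC1 | starting material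
10 | β-cyclogeraniol ((2,6,6-trimethylcyclohex-1-en-1-yl)methanol) | CC1=C(CO)C(C)(C)CCC1 | intermediate
11 | [(1R,6R)-2,2,6-trimethyl-7-oxabicyclo[4.1.0]heptan-1-yl]methanol | C[C@@]12CCCC(C)(C)[C@]1(CO)O2 | intermediate
12 | (1S,6R)-2,2,6-trimethyl-7-oxabicyclo[4.1.0]heptane-1-carbaldehyde | C[C@@]12CCCC(C)(C)[C@]1(C=O)O2 | intermediate
13 | (1R,6R)-1-ethynyl-2,2,6-trimethyl-7-oxabicyclo[4.1.0]heptane | C[C@@]12CCCC(C)(C)[C@]1(C#C)O2 | intermediate
14 | ethyl (2E)-3-methyl-5-[(1R,6R)-2,2,6-trimethyl-7-oxabicyclo[4.1.0]heptan-1-yl]pent-2-en-4-ynoate | C[C@@]12CCCC(C)(C)[C@]1(C#C/C(C)=C/C(=O)OCC)O2 | intermediate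
15 | diisobutylaluminium alkoxide of (2E)-3-methyl-5-[(1R,6R)-2,2,6-trimethyl-7-oxabicyclo[4.1.0]heptan-1-yl]pent-2-en-4-yn-1-ol | C[C@@]12CCCC(C)(C)[C@]1(C#C/C(C)=C/CO[Al](CC(C)C)CC(C)C)O2 | intermediate
16 | (2E)-5-[(2R)-2-hydroxy-2,6,6-trimethylcyclohexylidene]-3-methylpenta-2,4-dien-1-ol, allene axis R (carotenoid 5'R,6'R) | C[C@@]1(O)CCCC(C)(C)C1=[C@@]=C([H])/C(C)=C/CO | intermediate
17 | (2E)-3-[(2S,7aR)-4,4,7a-trimethyl-2,4,5,6,7,7a-hexahydro-1-benzofuran-2-yl]but-2-en-1-ol | OC/C=C(\C)[C@@H]1C=C2C(C)(C)CCC[C@@]2(C)O1 | intermediate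
18 | (2E)-3-[(2S,7aR)-4,4,7a-trimethyl-2,4,5,6,7,7a-hexahydro-1-benzofuran-2-yl]but-2-enal | O=C/C=C(\C)[C@@H]1C=C2C(C)(C)CCC[C@@]2(C)O1 | intermediate
19 | trimethyl{(3E,5E)-6-[(2S,7aR)-4,4,7a-trimethyl-2,4,5,6,7,7a-hexahydro-1-benzofuran-2-yl]hepta-3,5-dien-1-yn-1-yl}silane | C[Si](C)(C)C#C/C=C/C=C(\C)[C@@H]1C=C2C(C)(C)CCC[C@@]2(C)O1 | intermediate
20 | (2S,7aR)-2-[(2E,4E)-hepta-2,4-dien-6-yn-2-yl]-4,4,7a-trimethyl-2,4,5,6,7,7a-hexahydro-1-benzofuran (C18 dienyne) | C#C/C=C/C=C(\C)[C@@H]1C=C2C(C)(C)CCC[C@@]2(C)O1 | intermediate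
21 | ketoisophorone (2,6,6-trimethylcyclohex-2-ene-1,4-dione) | CC1=CC(=O)CC(C)(C)C1=O | starting material
22 | (4R)-4-hydroxy-2,6,6-trimethylcyclohex-2-en-1-one | CC1=C[C@H](O)CC(C)(C)C1=O | intermediate
23 | (4R)-4-(tert-butyldimethylsilyloxy)-2,6,6-trimethylcyclohex-2-en-1-one | CC1=C[C@H](O[Si](C)(C)C(C)(C)C)CC(C)(C)C1=O | intermediate
24 | lithium (4S)-4-(tert-butyldimethylsilyloxy)-2,6,6-trimethylcyclohex-1-en-1-olate | [Li+].CC1=C([O-])C(C)(C)C[C@@H](O[Si](C)(C)C(C)(C)C)C1 | intermediate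
25 | (4S)-4-(tert-butyldimethylsilyloxy)-2,6,6-trimethylcyclohex-1-en-1-yl trifluoromethanesulfonate | CC1=C(OS(=O)(=O)C(F)(F)F)C(C)(C)C[C@@H](O[Si](C)(C)C(C)(C)C)C1 | intermediate
26 | methyl (4S)-4-(tert-butyldimethylsilyloxy)-2,6,6-trimethylcyclohex-1-ene-1-carboxylate | CC1=C(C(=O)OC)C(C)(C)C[C@@H](O[Si](C)(C)C(C)(C)C)C1 | intermediate
27 | [(4S)-4-(tert-butyldimethylsilyloxy)-2,6,6-trimethylcyclohex-1-en-1-yl]methanol | CC1=C(CO)C(C)(C)C[C@@H](O[Si](C)(C)C(C)(C)C)C1 | intermediate
28 | [(1S,4R,6S)-4-(tert-butyldimethylsilyloxy)-2,2,6-trimethyl-7-oxabicyclo[4.1.0]heptan-1-yl]methanol | C[C@]12C[C@H](O[Si](C)(C)C(C)(C)C)CC(C)(C)[C@@]1(CO)O2 | intermediate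
29 | (1R,4R,6S)-4-(tert-butyldimethylsilyloxy)-2,2,6-trimethyl-7-oxabicyclo[4.1.0]heptane-1-carbaldehyde | C[C@]12C[C@H](O[Si](C)(C)C(C)(C)C)CC(C)(C)[C@@]1(C=O)O2 | intermediate
30 | (1S,4R,6S)-4-(tert-butyldimethylsilyloxy)-1-ethynyl-2,2,6-trimethyl-7-oxabicyclo[4.1.0]heptane | C[C@]12C[C@H](O[Si](C)(C)C(C)(C)C)CC(C)(C)[C@@]1(C#C)O2 | intermediate
31 | (2E)-5-[(1S,4R,6S)-4-(tert-butyldimethylsilyloxy)-2,2,6-trimethyl-7-oxabicyclo[4.1.0]heptan-1-yl]-3-methylpent-2-en-4-yn-1-ol | C[C@]12C[C@H](O[Si](C)(C)C(C)(C)C)CC(C)(C)[C@@]1(C#C/C(C)=C/CO)O2 | intermediate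
32 | bis[diethoxy(methyl)silyl] ether of allenediol 33 | C[C@]1(O[Si](C)(OCC)OCC)C[C@H](O[Si](C)(C)C(C)(C)C)CC(C)(C)C1=[C@@]=C([H])/C(C)=C/CO[Si](C)(OCC)OCC | intermediate
33 | (2E)-5-[(2S,4R)-4-(tert-butyldimethylsilyloxy)-2-hydroxy-2,6,6-trimethylcyclohexylidene]-3-methylpenta-2,4-dien-1-ol, allene axis R (carotenoid 3R,5S,6R) | C[C@]1(O)C[C@H](O[Si](C)(C)C(C)(C)C)CC(C)(C)C1=[C@@]=C([H])/C(C)=C/CO | intermediate
34 | (2E)-3-[(2S,6R,7aS)-6-(tert-butyldimethylsilyloxy)-4,4,7a-trimethyl-2,4,5,6,7,7a-hexahydro-1-benzofuran-2-yl]but-2-en-1-ol | OC/C=C(\C)[C@@H]1C=C2C(C)(C)C[C@@H](O[Si](C)(C)C(C)(C)C)C[C@]2(C)O1 | intermediate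
35 | (2E)-3-[(2S,6R,7aS)-6-(tert-butyldimethylsilyloxy)-4,4,7a-trimethyl-2,4,5,6,7,7a-hexahydro-1-benzofuran-2-yl]but-2-enal | O=C/C=C(\C)[C@@H]1C=C2C(C)(C)C[C@@H](O[Si](C)(C)C(C)(C)C)C[C@]2(C)O1 | intermediate
36 | C-trimethylsilyl derivative of dienyne 37 | C[Si](C)(C)C#C/C=C/C=C(\C)[C@@H]1C=C2C(C)(C)C[C@@H](O[Si](C)(C)C(C)(C)C)C[C@]2(C)O1 | intermediate
37 | (2S,6R,7aS)-6-(tert-butyldimethylsilyloxy)-2-[(2E,4E)-hepta-2,4-dien-6-yn-2-yl]-4,4,7a-trimethyl-2,4,5,6,7,7a-hexahydro-1-benzofuran | C#C/C=C/C=C(\C)[C@@H]1C=C2C(C)(C)C[C@@H](O[Si](C)(C)C(C)(C)C)C[C@]2(C)O1 | intermediate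
38 | dimethyl{(1E,3E,5E)-2-methyl-6-[(2S,6R,7aS)-6-(tert-butyldimethylsilyloxy)-4,4,7a-trimethyl-2,4,5,6,7,7a-hexahydro-1-benzofuran-2-yl]hepta-1,3,5-trien-1-yl}alane | C[Al](C)/C=C(\C)/C=C/C=C(\C)[C@@H]1C=C2C(C)(C)C[C@@H](O[Si](C)(C)C(C)(C)C)C[C@]2(C)O1 | intermediate
39 | (2S,6R,7aS)-2-[(2E,4E,6E,8E)-9-bromo-6-methylnona-2,4,6,8-tetraen-2-yl]-6-(tert-butyldimethylsilyloxy)-4,4,7a-trimethyl-2,4,5,6,7,7a-hexahydro-1-benzofuran (C21 bromide) | Br/C=C/C=C(C)/C=C/C=C(\C)[C@@H]1C=C2C(C)(C)C[C@@H](O[Si](C)(C)C(C)(C)C)C[C@]2(C)O1 | intermediate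
40 | dimethyl{(1E,3E,5E)-2-methyl-6-[(2S,7aR)-4,4,7a-trimethyl-2,4,5,6,7,7a-hexahydro-1-benzofuran-2-yl]hepta-1,3,5-trien-1-yl}alane | C[Al](C)/C=C(\C)/C=C/C=C(\C)[C@@H]1C=C2C(C)(C)CCC[C@@]2(C)O1 | intermediate
41 | 3-O-(tert-butyldimethylsilyl) ether of the target | CC(/C=C/C=C(\C)[C@@H]1C=C2C(C)(C)CCC[C@@]2(C)O1)=C\C=C\C=C(C)\C=C\C=C(/C)[C@@H]1C=C2C(C)(C)C[C@@H](O[Si](C)(C)C(C)(C)C)C[C@]2(C)O1 | intermediate
42 | (3R,5S,8S,5'R,8'S)-5,8:5',8'-diepoxy-5,8,5',8'-tetrahydro-β,β-caroten-3-ol | CC(/C=C/C=C(\C)[C@@H]1C=C2C(C)(C)CCC[C@@]2(C)O1)=C\C=C\C=C(C)\C=C\C=C(/C)[C@@H]1C=C2C(C)(C)C[C@@H](O)C[C@]2(C)O1 | target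

Total step count: 29. Longest linear sequence: 16 steps (steps 14 to 29, from 21).

Steps most likely to fail

Step 28. The aluminium and zirconium Lewis acids may ionise the doubly allylic C8'–O bond, which would cause ring opening, methyl transfer or C8' epimerisation before or during methylalumination. Transfer of the alkenyl group to palladium may also be sluggish. The fallback sets out from 20 and avoids Lewis acids altogether. Copper-catalysed methylboration (CuCl, Xantphos, NaOt-Bu, B2pin2, MeI, THF) proceeds by syn-borylcupration with boron at C14', followed by methylation of the carbon–copper bond. It would give the (E)-alkenylboronic acid pinacol ester F1. Suzuki–Miyaura coupling of this ester with 39 (Pd(PPh3)4, aq. K3PO4, THF, dark) comes back to the route at 41.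

Step 23. The anti selectivity may erode through oxygen-directed hydride delivery, or hydrocupration of the hindered enyne may be slow and allow reduction elsewhere. The fallback sets out from 31 and gives up kinetic control at C8. Treatment with i-Bu2AlH as in step 10 would give, by syn opening, the axis-epimeric allenediol F2. AuCl3 in THF would then convert it into the C8-epimeric furanoid alcohol F3. Furanoid oxides equilibrate at C8 under acid catalysis (catalytic pyridinium p-toluenesulfonate, CH2Cl2). This equilibration, with chromatographic separation and recycling of the unwanted epimer, comes back to the route at 34.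

Step 11. Gold may induce competing cyclopentannulation of the vinylallene, or reversible ionisation at C8' may partly erase the axis-to-centre transfer. The fallback sets out from 16 and replaces π-acid catalysis with an electrophile-induced ring closure. Iodocyclisation (N-iodosuccinimide, NaHCO3, CH2Cl2, −20 °C) involves anti attack of the C5' hydroxyl on the iodonium-activated C7'=C8' bond and would give the 3-iodo-2,5-dihydrofuran F4. Palladium-catalysed hydrodeiodination (Pd(PPh3)4, n-Bu3SnH, THF) comes back to the route at 17.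

Further compounds
F1 | step 28 | 4,4,5,5-tetramethyl-2-{(1E,3E,5E)-2-methyl-6-[(2S,7aR)-4,4,7a-trimethyl-2,4,5,6,7,7a-hexahydro-1-benzofuran-2-yl]hepta-1,3,5-trien-1-yl}-1,3,2-dioxaborolane | CC1(C)OB(/C=C(\C)/C=C/C=C(\C)[C@@H]2C=C3C(C)(C)CCC[C@@]3(C)O2)OC1(C)C
F2 | step 23 | (2E)-5-[(2S,4R)-4-(tert-butyldimethylsilyloxy)-2-hydroxy-2,6,6-trimethylcyclohexylidene]-3-methylpenta-2,4-dien-1-ol, allene axis S | C[C@]1(O)C[C@H](O[Si](C)(C)C(C)(C)C)CC(C)(C)C1=[C@]=C([H])/C(C)=C/CO
F3 | step 23 | (2E)-3-[(2R,6R,7aS)-6-(tert-butyldimethylsilyloxy)-4,4,7a-trimethyl-2,4,5,6,7,7a-hexahydro-1-benzofuran-2-yl]but-2-en-1-ol | OC/C=C(\C)[C@H]1C=C2C(C)(C)C[C@@H](O[Si](C)(C)C(C)(C)C)C[C@]2(C)O1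
F4 | step 11 | (2E)-3-[(2R,7aR)-3-iodo-4,4,7a-trimethyl-2,4,5,6,7,7a-hexahydro-1-benzofuran-2-yl]but-2-en-1-ol | OC/C=C(\C)[C@@H]1C(I)=C2C(C)(C)CCC[C@@]2(C)O1
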